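## Retrosynthetic overview

1. The target is cut at both exocyclic C–C bonds of the cyclohexene in one step: an enantioselective, desymmetrising three-component syn-1,2-alkenyl-arylation of the achiral diene 1,4-dimethylcyclohexa-1,3-diene with (E)-8-(2-iodoethenyl)-7-methoxycoumarin and a 7-methoxycoumarin-6-yl boronate. This step sets both stereocentres.
2. The symmetric diene comes from p-xylene by Birch dearomatisation and isomerisation into conjugation.
3. The alkenyl iodide comes from umbelliferone by C8 formylation, O-methylation and iodo-olefination.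
4. The boronate comes from 5-bromo-2-hydroxy-4-methoxybenzaldehyde by Wittig/lactonisation and borylation.
5. Ring order: the carbocycle is the former p-xylene ring and is never closed; the 8-linked coumarin is bought intact; the pyranone of the 6-linked coumarin is closed in the boronate branch; no ring is formed in the key step.

Assumption: the sense of induction of the PyOx–palladium catalyst on this new substrate cannot be predicted with certainty; the (S)-ligand is written, and the (R)-ligand is used instead if the first run (chiral HPLC plus ECD or X-ray) shows the mirror-image product.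

## Route

Step 1
Reactants: 1 p-xylene (1,4-dimethylbenzene)
Product: 2 1,4-dimethylcyclohexa-1,4-diene
Conditions: Li (2.5 equiv), NH3(l)/THF, EtOH (2.5 equiv), −78 → −33 °C; H2O work-up
Reagents that add atoms: none
Why: Birch reduction leaves the alkyl groups on the remaining double bonds, so p-xylene gives one achiral skipped diene.

Step 2
Reactants: 2 1,4-dimethylcyclohexa-1,4-diene
Product: 3 1,4-dimethylcyclohexa-1,3-diene
Conditions: KOtBu (0.2 equiv), DMSO, 50 °C, 2 h; pentane extraction; AgNO3-on-silica chromatography
Reagents that add atoms: none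
Why: Base-catalysed prototropic isomerisation gives the equilibrium mixture in which the conjugated diene with two trisubstituted double bonds is expected to be the main component (roughly 60 %, an estimate), and the more strongly silver-binding isomers, including recyclable 2, are removed by argentation chromatography.

Step 3
Reactants: 4 umbelliferone (7-hydroxy-2H-chromen-2-one)
Product: 6 7-hydroxy-2-oxo-2H-chromene-8-carbaldehyde, via aldiminium trifluoroacetate 5 (not isolated)
Conditions: hexamethylenetetramine (2 equiv), TFA, reflux, 8 h; then H2O, 60 °C, 1 h; crystallisation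
Reagents that add atoms: hexamethylenetetramine, C1N2CN3CN1CN(C2)C3; water, O
Why: Duff formylation attacks C8, the most nucleophilic carbon of 7-hydroxycoumarin (ortho to the OH and flanked by both oxygens), and the aminomethyl arene is oxidised in situ by hydride transfer to the iminium ion that water hydrolyses to the aldehyde.

Step 4
Reactants: 6 7-hydroxy-2-oxo-2H-chromene-8-carbaldehyde
Product: 7 7-methoxy-2-oxo-2H-chromene-8-carbaldehyde
Conditions: MeI (1.5 equiv), K2CO3 (2 equiv), acetone, reflux
Reagents that add atoms: iodomethane, CI
Why: Williamson O-methylation of the phenolate (SN2) leaves the lactone and the aldehyde untouched.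

Step 5
Reactants: 7 7-methoxy-2-oxo-2H-chromene-8-carbaldehyde
Product: 8 8-[(E)-2-iodoethenyl]-7-methoxy-2H-chromen-2-one
Conditions: CrCl2 (6 equiv), CHI3 (2 equiv), THF/1,4-dioxane 1:4, 0 °C → rt
Reagents that add atoms: iodoform, IC(I)I
Why: Takai iodo-olefination: the geminal dichromium species from iodoform adds to the aldehyde and eliminates to the (E)-alkenyl iodide (E:Z usually at least 10:1 for aryl aldehydes), while chromium dichloride does not reduce the coumarin.

Step 6
Reactants: 9 5-bromo-2-hydroxy-4-methoxybenzaldehyde
Product: 11 6-bromo-7-methoxy-2H-chromen-2-one, via hydroxycinnamate ester 10 (not isolated)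
Conditions: Ph3P=CHCO2Et (1.2 equiv), N,N-diethylaniline, reflux (about 215 °C), 4 h
Reagents that add atoms: ethyl (triphenylphosphoranylidene)acetate, CCOC(=O)C=P(c1ccccc1)(c1ccccc1)c1ccccc1
Why: Wittig olefination followed in the same pot by thermal E-to-Z isomerisation and lactonisation with loss of ethanol closes the pyranone ring and places bromine at C6 and methoxy at C7 without ambiguity.

Step 7
Reactants: 11 6-bromo-7-methoxy-2H-chromen-2-one
Product: 12 7-methoxy-6-(4,4,5,5-tetramethyl-1,3,2-dioxaborolan-2-yl)-2H-chromen-2-one
Conditions: B2pin2 (1.2 equiv), Pd(dppf)Cl2 (3 mol %), KOAc (3 equiv), 1,4-dioxane, 90 °C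
Reagents that add atoms: bis(pinacolato)diboron, CC1(C)OB(OC1(C)C)B1OC(C)(C)C(C)(C)O1
Why: Miyaura borylation with the weak base KOAc converts the aryl bromide into the pinacol boronate without biaryl coupling or lactone opening.

Step 8
Reactants: 3 1,4-dimethylcyclohexa-1,3-diene (4 equiv); 8 8-[(E)-2-iodoethenyl]-7-methoxy-2H-chromen-2-one (1 equiv); 12 7-methoxy-6-(4,4,5,5-tetramethyl-1,3,2-dioxaborolan-2-yl)-2H-chromen-2-one (1.5 equiv)
Product: 13 6-[(1S,6S)-6-[(E)-2-(7-methoxy-2-oxo-2H-chromen-8-yl)ethenyl]-3,6-dimethylcyclohex-2-en-1-yl]-7-methoxy-2H-chromen-2-one (aryl at C1 cis to the styryl group at C6)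
Conditions: Pd2(dba)3 (5 mol %), (S)-4-tert-butyl-2-[5-(trifluoromethyl)pyridin-2-yl]-4,5-dihydrooxazole (12 mol %), AgOTf (1.1 equiv), KF (2.2 equiv), DMA, 40 °C, 12 added over 6 h; recrystallisation
Reagents that add atoms: none
Why: Proposed new method: oxidative addition of 8 to zerovalent palladium and iodide abstraction by silver give a cationic alkenylpalladium–PyOx species that adds syn to one of the two enantiotopic faces of a methyl-bearing terminus of 3 under ligand control, creating the quaternary C6, and the resulting π-allyl, locked on the face that received the alkenyl group, is arylated after fluoride-assisted transmetalation from 12 by inner-sphere reductive elimination at its secondary terminus, so aryl and alkenyl end up cis, the alkene geometry of 8 is retained and the C2=C3(CH3) double bond remains; the closest known reaction types are the palladium-catalysed three-component 1,2-alkenyl-arylation of 1,3-dienes with alkenyl triflates and arylboronic acids and the enantioselective PyOx–palladium Heck alkenylation of trisubstituted alkenes that builds methyl/alkenyl quaternary centres.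

## Compound list

1 | p-xylene (1,4-dimethylbenzene) | Cc1ccc(C)cc1 | starting material
2 | 1,4-dimethylcyclohexa-1,4-diene | CC1=CCC(C)=CC1 | intermediate
3 | 1,4-dimethylcyclohexa-1,3-diene | CC1=CC=C(C)CC1 | intermediate
4 | umbelliferone (7-hydroxy-2H-chromen-2-one) | O=c1ccc2ccc(O)cc2o1 | starting material
5 | (7-hydroxy-2-oxo-2H-chromen-8-yl)methaniminium trifluoroacetate (not isolated; drawn N-unsubstituted, in the flask the nitrogen still carries hexamine-derived residues) | [NH2+]=Cc1c(O)ccc2ccc(=O)oc12.[O-]C(=O)C(F)(F)F | intermediate
6 | 7-hydroxy-2-oxo-2H-chromene-8-carbaldehyde | O=Cc1c(O)ccc2ccc(=O)oc12 | intermediate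
7 | 7-methoxy-2-oxo-2H-chromene-8-carbaldehyde | COc1ccc2ccc(=O)oc2c1C=O | intermediate
8 | 8-[(E)-2-iodoethenyl]-7-methoxy-2H-chromen-2-one | COc1ccc2ccc(=O)oc2c1/C=C/I | intermediate
9 | 5-bromo-2-hydroxy-4-methoxybenzaldehyde | COc1cc(O)c(C=O)cc1Br | starting material
10 | ethyl (E)-3-(5-bromo-2-hydroxy-4-methoxyphenyl)prop-2-enoate (not isolated) | CCOC(=O)/C=C/c1cc(Br)c(OC)cc1O | intermediate
11 | 6-bromo-7-methoxy-2H-chromen-2-one | COc1cc2oc(=O)ccc2cc1Br | intermediate
12 | 7-methoxy-6-(4,4,5,5-tetramethyl-1,3,2-dioxaborolan-2-yl)-2H-chromen-2-one | COc1cc2oc(=O)ccc2cc1B1OC(C)(C)C(C)(C)O1 | intermediate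
13 | 6-[(1S,6S)-6-[(E)-2-(7-methoxy-2-oxo-2H-chromen-8-yl)ethenyl]-3,6-dimethylcyclohex-2-en-1-yl]-7-methoxy-2H-chromen-2-one | COc1cc2oc(=O)ccc2cc1[C@H]1C=C(C)CC[C@@]1(C)/C=C/c1c(OC)ccc2ccc(=O)oc12 | target

## Step count and risk

Total: 8 steps. Longest linear sequence: 4 steps (4 → 6 → 7 → 8 → 13).

The three steps most likely to fail are step 8, step 2 and step 5.

**Step 8** is an unprecedented combination. The main risks are direct alkenyl–aryl coupling before the hindered diene terminus inserts, β-hydride loss from the π-allyl, and insufficient er. The fallback sets out from 11 and 7 and comes back at 13, building the cyclohexene by an enantioselective Diels–Alder reaction instead.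
- Heck coupling of 11 with isoprene (Pd(OAc)2, P(o-tol)3, Et3N, DMF, 100 °C, sealed tube) gives (E)-7-methoxy-6-(3-methylbuta-1,3-dien-1-yl)-2H-chromen-2-one F1.
- F1 and methacrolein (3 equiv) react under catalysis by triflimide-activated (R)-o-tolyl oxazaborolidine (20 mol %, CH2Cl2, −78 °C; antipode chosen by the same check as in the assumption). The expected product is the ortho, formyl-endo adduct (1R,2R)-2-(7-methoxy-2-oxo-2H-chromen-6-yl)-1,4-dimethylcyclohex-3-ene-1-carbaldehyde F2, with aryl and formyl cis.
- In parallel, 7 is reduced (NaBH4, MeOH, 0 °C) to 8-(hydroxymethyl)-7-methoxy-2H-chromen-2-one F3, which P(OEt)3 and ZnI2 (toluene, reflux) convert directly into diethyl [(7-methoxy-2-oxo-2H-chromen-8-yl)methyl]phosphonate F4.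
- Horner–Wadsworth–Emmons reaction of F4 (KHMDS, THF, −78 °C → rt) with the non-enolisable aldehyde F2 gives 13 with the E double bond and the same cis (1S,6S) core.

**Step 2** gives an equilibrium mixture. A conjugated isomer with a methyl group on an sp3 carbon would insert faster than 3 in step 8 if it is not removed. The fallback sets out from 2 and comes back at 3 under kinetic control.
- 2 is mono-hydrochlorinated (HCl, 1.0 equiv, 4 M in dioxane, CH2Cl2, −40 °C) to the tertiary chloride 4-chloro-1,4-dimethylcyclohex-1-ene F5.
- DBU (neat, 80 °C) then eliminates HCl through the allylic C–H next to the remaining double bond. This gives 3, with only 2 and an exocyclic isomer as possible side products, and both are easily removed on AgNO3-silica.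

**Step 5** can suffer from a low E:Z ratio or from poor conversion of the doubly ortho-substituted aldehyde. The fallback sets out from 7 and comes back at 8 by halodecarboxylation.
- Knoevenagel–Doebner condensation of 7 with malonic acid (pyridine, cat. piperidine, 90 °C) gives (E)-3-(7-methoxy-2-oxo-2H-chromen-8-yl)prop-2-enoic acid F6.
- Hunsdiecker-type iododecarboxylation (N-iodosuccinimide, cat. Et3N, CH2Cl2, rt) converts F6 into 8 with the E geometry that is usual for electron-rich cinnamic acids.

## Further compounds

F1 | step 8 | (E)-7-methoxy-6-(3-methylbuta-1,3-dien-1-yl)-2H-chromen-2-one | COc1cc2oc(=O)ccc2cc1/C=C/C(C)=C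
F2 | step 8 | (1R,2R)-2-(7-methoxy-2-oxo-2H-chromen-6-yl)-1,4-dimethylcyclohex-3-ene-1-carbaldehyde | COc1cc2oc(=O)ccc2cc1[C@H]1C=C(C)CC[C@@]1(C)C=O
F3 | step 8 | 8-(hydroxymethyl)-7-methoxy-2H-chromen-2-one | COc1ccc2ccc(=O)oc2c1CO
F4 | step 8 | diethyl [(7-methoxy-2-oxo-2H-chromen-8-yl)methyl]phosphonate | CCOP(=O)(OCC)Cc1c(OC)ccc2ccc(=O)oc12
F5 | step 2 | 4-chloro-1,4-dimethylcyclohex-1-ene | CC1=CCC(C)(Cl)CC1
F6 | step 5 | (E)-3-(7-methoxy-2-oxo-2H-chromen-8-yl)prop-2-enoic acid | COc1ccc2ccc(=O)oc2c1/C=C/C(O)=O
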